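Reagent in the second phase and the volume ratio stand the same in the red run, the teal run and the new flask, so between them the substrate charge is what moves.

all flasks: reagent in the second phase 0.891 M
- red: substrate 0.41 M; run made earlier
- teal: substrate 1.6 M; run made earlier
- flask: substrate 0.81 M; time 15 min; volume of the second phase over the first 0.50

| run | time / min | target / % | crystals / % |
|---|---|---|---|
| red | 0.833 | 3 | 0 |
| red | 2.50 | 4 | 1 |
| red | 4.00 | 11 | 3 |
| red | 6.00 | 13 | 4 |
| red | 10.0 | 18 | 0 |
| red | 12.0 | 20 | 1 |
| red | 15.0 | 20 | 0 |
| teal | 2.00 | 4 | 0 |
| teal | 4.00 | 0 | 1 |
| teal | 6.00 | 6 | 0 |
| teal | 8.00 | 6 | 1 |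
| teal | 10.0 | 7 | 0 |
| teal | 12.0 | 8 | 0 |
| teal | 15.0 | 6 | 1 |

(standard deviation of a reading: 2 percentage points)

- the target and product in the second phase and crystals together standing at 15 min, as a percentage of the substrate charged
- concentration of target in solution at 15 min, in percent of saturation

Turn the question round: for the new flask to hold the fraction of its charge that the red run holds late, that fraction would have to stay level as the charge grows. The readings say otherwise: late in the red run the target reads 20.0% on average, and late in the teal run 7.00%, each single reading with a scatter of 2 percentage points.

standing order = 1 + ln(7.00% / 20.0%) / ln(1.6 M / 0.41 M) = 0.229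

This is the standing order, an apparent order: the power of the substrate charge to which the late amount of target rises, with reagent in the second phase and the volume ratio held. A level fraction needs an order of one, and these runs read far less. My own reckoning for the new flask:

fraction at 15 min = 20.0% × (0.81 M / 0.41 M)^(0.229 − 1) = 11.8%

The forecast, “Interpolating on a log scale”, gave 12.5% (9.5% to 16%), above mine, and 75% of saturation (40% to 100%).

The new flask gives 13.7%, inside the forecast's range for it, and 31.6% of saturation, below the forecast's range for saturation.

    reagent in the reaction phase ⇌ reagent in the second phase, rate k1*([reagent in the reaction phase] - [reagent in the second phase]/K1) per volume of the first phase (partition coefficient = 55.0, kL = 0.0160 s⁻¹)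
    substrate + reagent in the reaction phase → target (k = 0.0510 M⁻¹ s⁻¹)
    target ⇌ product in the second phase, rate k3*([target] - [product in the second phase]/K3) per volume of the first phase (partition coefficient = 0.520, kL = 0.0230 s⁻¹)
    target → decomposed product (k = 0.00260 s⁻¹)
    crystals ⇌ target, rate k5*(cs5 - [target]) while solid is left; crystals form when [target] > cs5 (solubility = 0.280 M, k = 1.60 s⁻¹)
    substrate → decomposition product (k = 1.10 × 10⁻⁵ s⁻¹)

In the new flask, dissolved target is made 1.48 times as fast as it is used up at 6.53 min, each step taken net and its going into other forms counted as use. At 15.0 min that ratio is 1.00, and at 30.0 min target, product in the second phase and crystals together stand at 10.8% in that flask. Carried from the new flask's 13.7% with the standing order 0.229, a substrate charge of 1.48 M reckons to 8.64%, a move of 5.1 points; the simulated flask at that charge has moved by 5 points.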